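## The problem

The target, 2-[(3S,6R)-6-[(6E)-hexadec-6-en-4-yn-1-yl]-6-methoxy-1,2-dioxan-3-yl]acetic acid (23), is a monocyclic peroxide. Its 1,2-dioxane ring (O1, O2, C3, C4, C5, C6) carries a CH2CO2H arm on C3, and C6 is a methyl peroxyketal bearing a sixteen-carbon (E)-enyne chain. The two stereocentres are 1,4-related. C3 is a secondary peroxy carbon that cannot be epimerised and must therefore be set absolutely. C6 is a ketal centre that can ionise. In the target the methoxy group and the acetic acid arm are cis, so that in the chair the methoxy group is axial and both carbon substituents are equatorial, which is the anomerically favoured arrangement. C3 can therefore control C6 under equilibrating conditions, but not the reverse. The O–O bond excludes hydride reagents, hydrogenation, low-valent metals and strong base (Kornblum–DeLaMare cleavage at C3–H, retro-oxa-Michael opening of the β-peroxy carbonyl unit). The peroxyketal is acid-labile, and the conjugated enyne does not survive ozone. Since the geminal methoxy/peroxy pattern at C6 is most directly made by ozonolysis of a 1,1-disubstituted alkene in methanol, the enyne has to be attached after the peroxide is in place, by a mild coupling. The feature that opens the route is that the peroxide oxygen on C3 is β to the C1 carboxyl: C1–C2–C3–O is the backbone of a 4-alkyl oxetan-2-one, and a hydroperoxide oxygen on C6 stands exactly six atoms from C3.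

## Retrosynthesis

**Side chain.** Acid 23 is taken back to its methyl ester 21, and 21 is cut at the bond between the alkyne carbon C5′ and the alkene carbon C6′, giving dioxane alkyne 17 and (E)-1-iodoundec-1-ene (20). A cut inside the alkene (olefination) would place an aldehyde on a peroxide and leave the E geometry to chance. A cut at C3′–C4′ would require an acetylide alkylation in the presence of the O–O bond. The chosen cut removes eleven carbons and the ozone-sensitive alkene in one operation. It asks for a room-temperature Sonogashira coupling that tolerates a dialkyl peroxide, followed by a gentle saponification. Iodide 20 comes in one step from undec-1-yne (18).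

**Ester, silyl cap and C6.** Alkyne 17 is related to acid 15 by esterification, epimerisation at C6 and removal of an alkynyl trimethylsilyl group, passing through silyl ester 16. Because the wanted C6 epimer is the thermodynamic one, nothing earlier needs to control C6. The precursor 15 is therefore allowed to be a mixture at C6 with only C3 defined.

**Ring (key disconnection).** Acid 15 is cut at the O2–C3 bond. Three neighbouring cuts were weighed:
- Closing O1–C6 would need an enantiopure secondary hydroperoxide at C3.
- Forming O2–C3 by oxa-Michael addition to an enoate is not stereospecific.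
- Displacing a C3 sulfonate is stereospecific, but a β-sulfonyloxy ester eliminates under base, so C1 would have to be carried as a protected alcohol and oxidised afterwards.

The β-lactone 12 keeps the stereospecific displacement and avoids these penalties. The lactone oxygen is the leaving group and its configuration is defined. The carboxyl emerges free at the correct oxidation level. The four-membered ring resists E1cB loss. Precursor 12 has a single stereocentre that matters. The forward reaction must achieve alkyl–oxygen rather than acyl–oxygen cleavage.

**Hydroperoxy ketal.** In 12 the two C6–O bonds are cut back to the methylidene group of lactone 10. Ozonolysis in methanol installs OMe and OOH in one step and loses one carbon as formaldehyde. This is preferred to peroxyketalisation of a ketone, which needs acid and hydrogen peroxide in the presence of the lactone.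

**Lactone.** Lactone 10 is cut at C2–C3 and O–C1 to aldehyde 9 and a two-carbon ketene unit generated from an acetyl halide. A catalytic asymmetric [2+2] sets the only stereocentre that must be controlled. An aldol/lactonisation sequence would take three or more steps.

**Aldehyde.** Aldehyde 9 comes from ester 8 by partial reduction. Ester 8 is cut at C4–C5 by a Johnson–Claisen transform to allyl alcohol 5 and triethyl orthoacetate (6). The rearrangement forms the bond and also places the double bond in the 1,1-disubstituted position needed for ozonolysis.

**Allyl alcohol.** Alcohol 5 is cut at C6–C1′ to prop-2-yn-1-ol (2) and the Grignard reagent of (5-chloropent-1-yn-1-yl)trimethylsilane (1). Copper-catalysed carbomagnesiation of the propargyl alkoxide gives the 2-substituted allyl alcohol directly. The silyl cap makes the Grignard reagent possible and stays inert until step 7.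

## Roads not taken

**Alternative 1:** The cut is C4–C5, made as an alkene. A second-generation Grubbs catalyst would join the two vinyl groups of the acyclic bis-allylic peroxide A2 and give the 3,6-dihydro-1,2-dioxine A1 with loss of ethylene.
- Merits: ring-closing metathesis is a well-established closure and ruthenium carbenes tolerate dialkyl peroxides. C3 would derive from an easily made enantiopure allylic alcohol. In the reliability of the ring-forming event this road is better than the chosen plan.
- Weak points: A2 must be assembled by an intermolecular O–C bond formation between a tertiary, vinyl-substituted hydroperoxy ketal and a secondary allylic electrophile, where SN2′ attack and elimination compete. The hard bond is thus moved into a less favourable setting. The C4=C5 alkene must then be saturated next to an O–O bond and a silyl alkyne, for which only diimide is realistic. C1 arrives as a silyl ether and needs deprotection and a two-stage oxidation. C6 is no better controlled than here, and an allylic peroxyketal is a poor candidate for acid equilibration.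
- Comparison: the chosen plan offers a ring closed at the final saturation and oxidation level and an O–C3 bond made intramolecularly with defined stereochemistry, at least four operations shorter after ring formation.

**Alternative 2:** The cuts are C3–C4 and O1–C6. SnCl4 would ionise silylperoxy acetal A5 to a peroxycarbenium ion at C3. A ring CH2 of methoxycyclopropane A4 would attack it with ring opening to a C6 methoxycarbenium ion, and the peroxy oxygen would close on C6, giving A3 (identical with ester 21 of the present route).
- Merits: this is the most convergent road. Two bonds and the ring form in one step, the complete chain is carried in, no palladium step follows peroxide formation and only saponification remains. In step count it is clearly superior.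
- Weak points: the peroxycarbenium ion is planar, so A3 would be racemic at C3 and mixed at C6, and no chiral Lewis acid is known to control such an ion. A donor-only cyclopropane has no precedent as a three-carbon partner for a peroxycarbenium ion. SnCl4 may open A4 to a homoenolate on its own or attack the enyne, and the ester-destabilised cation may fragment.
- Comparison: the chosen plan offers the one thing this road cannot, absolute configuration at C3 from a catalytic asymmetric step and a stereospecific displacement.

**Alternative 3:** The cut is O1–C6. Anodic oxidation (Hofer–Moest type) of the α-methoxy acid A7 would expel CO2, and the C6 methoxycarbenium ion would be captured by the C3 hydroperoxide to give peroxyketal A6.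
- Merits: the cation forms without added acid. Closure through a chair-like oxocarbenium ion could place the methoxy group axially in the ring-forming event, which is better than the chosen plan, where C6 needs a separate equilibration. The full chain is present, so no coupling follows.
- Weak points: A7 contains an enantiopure secondary hydroperoxide, which is hard to make (displacement of a secondary sulfonate by hydrogen peroxide competes with elimination) and hard to carry. The hydroperoxide and the conjugated enyne are both oxidisable at the potential needed for a carboxylate. The quaternary α-methoxy acid needs its own construction. C1 again needs desilylation and oxidation.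
- Comparison: the chosen plan never handles a free secondary hydroperoxide and never exposes the enyne to an oxidant, because the enyne is installed last.

Key step: step 6

Assumption: the sense of induction of the aluminium triamine catalyst is taken from simple unbranched aldehydes, for which the (S,S)-ligand series gives (S)-4-alkyloxetan-2-ones; the (R,R)-ligand is therefore specified for (4R)-lactone 10.

## Route

Step 1
Reactants: 1 (5-chloropent-1-yn-1-yl)trimethylsilane; 2 prop-2-yn-1-ol
Product: 5 2-methylidene-7-(trimethylsilyl)hept-6-yn-1-ol, via Grignard reagent 3 (not isolated), via alkenylmagnesium chelate 4 (not isolated)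
Conditions: Mg (I2-activated), THF, 60 °C; then 2 (0.4 equiv), CuI (10 mol%), THF/Et2O, −10 → 23 °C; aq. NH4Cl
Reagents that add atoms: none
Why: Magnesium insertion into the primary chloride gives 3, the silyl cap removing the acidic alkyne proton. One equivalent deprotonates the alcohol, and copper-catalysed anti carbomagnesiation of the propargyl alkoxide places the alkyl group on the internal carbon to give chelate 4, which NH4Cl protonates to the 2-substituted allyl alcohol.

Step 2
Reactants: 5 2-methylidene-7-(trimethylsilyl)hept-6-yn-1-ol; 6 triethyl orthoacetate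
Product: 8 ethyl 4-methylidene-9-(trimethylsilyl)non-8-ynoate, via ketene acetal 7 (not isolated)
Conditions: 6 (6 equiv), EtCO2H (5 mol%), 140 °C, EtOH distilled off
Reagents that add atoms: none
Why: Johnson–Claisen rearrangement: acid-catalysed exchange gives ketene acetal 7, whose [3,3] shift forms the C4–C5 bond and moves the double bond into the 1,1-disubstituted position required for the later ozonolysis.

Step 3
Reactants: 8 ethyl 4-methylidene-9-(trimethylsilyl)non-8-ynoate
Product: 9 4-methylidene-9-(trimethylsilyl)non-8-ynal
Conditions: DIBAL-H (1.1 equiv), CH2Cl2, −78 °C; MeOH, then aq. Rochelle salt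
Reagents that add atoms: none
Why: Partial reduction of an unhindered ethyl ester by DIBAL-H stops at −78 °C at the aluminium hemiacetal, which releases the aldehyde on work-up; the alkene and the silyl alkyne are inert.

Step 4
Reactants: 9 4-methylidene-9-(trimethylsilyl)non-8-ynal
Product: 10 (4R)-4-[3-methylidene-8-(trimethylsilyl)oct-7-yn-1-yl]oxetan-2-one
Conditions: AcBr (1.9 equiv), iPr2NEt (1.7 equiv), (R,R)-MeAl[BnN(CH2CH(iPr)NSO2CF3)2] (10 mol%, from AlMe3 and the triamine), CH2Cl2, −50 °C
Reagents that add atoms: acetyl bromide, CC(=O)Br
Why: Catalytic asymmetric acyl halide–aldehyde cyclocondensation: ketene formed from acetyl bromide and the amine adds in a formal [2+2] to the aldehyde bound to the chiral aluminium Lewis acid. The catalyst shields one carbonyl face and so sets lactone C4 (the future C3) as R; unbranched aliphatic aldehydes are the best substrates of this reaction.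

Step 5
Reactants: 10 (4R)-4-[3-methylidene-8-(trimethylsilyl)oct-7-yn-1-yl]oxetan-2-one
Product: 12 (4R)-4-[3-hydroperoxy-3-methoxy-8-(trimethylsilyl)oct-7-yn-1-yl]oxetan-2-one (both epimers at the ketal carbon), via ketone O-oxide 11 (not isolated)
Conditions: O3/O2, CH2Cl2/MeOH (3:1), −78 °C, Sudan Red 7B end point; N2 purge; concentration below 25 °C
Reagents that add atoms: ozone, O=[O+][O-]; methanol, CO
Why: Ozone attacks the 1,1-disubstituted alkene far faster than the silyl alkyne, and cycloaddition–cycloreversion delivers formaldehyde and the more substituted ketone O-oxide 11, which methanol captures as the methoxy hydroperoxide. The β-lactone is inert to neutral methanol at −78 °C; the ketal centre forms without control and both epimers are carried on.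

Step 6
Reactants: 12 (4R)-4-[3-hydroperoxy-3-methoxy-8-(trimethylsilyl)oct-7-yn-1-yl]oxetan-2-one (both epimers at the ketal carbon)
Product: 15 2-[(3S)-6-methoxy-6-[5-(trimethylsilyl)pent-4-yn-1-yl]-1,2-dioxan-3-yl]acetic acid (C6 epimers), via potassium peroxide 13 (not isolated), via potassium carboxylate 14 (not isolated)
Conditions: KN(SiMe3)2 (1.0 equiv), 18-crown-6 (1.1 equiv), THF (0.01 M), −78 → 23 °C; then cold 0.5 M aq. HCl to pH 3–4; used crude
Reagents that add atoms: none
Why: Proposed new method: one equivalent of KN(SiMe3)2 removes only the hydroperoxide proton (pKa about 12, at least ten units below the lactone α-CH2), and the crown-separated peroxide anion of 13 attacks lactone C4 (the future C3) anti to the ring oxygen, so the O–C3 bond forms with inversion while the carboxylate of 14 leaves with release of four-ring strain; the closest known reaction types are the 6-exo alkylation of hydroperoxy ketals by tethered sulfonates or oxetanes to give 1,2-dioxanes and the alkyl–oxygen (SN2) opening of 4-alkyl β-lactones by azide, thiolate and sulfonamide anions, whose conjugate acids lie in the same pKa range as a hydroperoxide. The 1,2-dioxane closes in a 6-exo-tet mode, the six ring atoms being O, O, C6, C5, C4 and C3 and the breaking C–O bond lying outside the new ring. The new stereocentre C3 is under substrate control alone: backside displacement turns the (4R) lactone carbon into (3S), so its enantiopurity is that fixed in step 4. The step needs alkyl–oxygen cleavage to beat acyl attack and elimination. Acyl attack within the molecule would require an eight-membered perester, and between molecules it is held back by the 0.01 M dilution and by the bulk of the tertiary peroxide. Elimination to the enoate is disfavoured because the lactone enolate has its C4–O bond in the nodal plane of the π system and because no base stronger than the peroxide anion is present. After closure the only base left is a carboxylate, too weak to start Kornblum–DeLaMare cleavage at C3–H or retro-oxa-Michael opening, and both C6 epimers of 12 are expected to close, C6 being settled in step 7.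

Step 7
Reactants: 15 2-[(3S)-6-methoxy-6-[5-(trimethylsilyl)pent-4-yn-1-yl]-1,2-dioxan-3-yl]acetic acid (C6 epimers)
Product: 17 methyl 2-[(3S,6R)-6-methoxy-6-(pent-4-yn-1-yl)-1,2-dioxan-3-yl]acetate, via silyl-capped methyl ester 16 (not isolated)
Conditions: TsOH·H2O (0.1 equiv), MeOH, 23 °C; then K2CO3 (0.6 equiv), 0 → 23 °C; chromatography, minor (6S) epimer returned to TsOH/MeOH
Reagents that add atoms: methanol, CO
Why: Fischer esterification and acid-catalysed ionisation of the peroxyketal (loss and re-addition of methanol at C6) run side by side, so C6 should equilibrate towards the epimer with axial methoxy (anomeric effect) and both carbon substituents equatorial, which is the (3S,6R) arrangement of 16; C3 is not touched. Excess K2CO3 then neutralises the acid and the methoxide formed removes the alkynyl silyl group under conditions too mild to enolise the β-peroxy ester.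

Step 8
Reactants: 18 undec-1-yne
Product: 20 (E)-1-iodoundec-1-ene, via alkenylzirconocene chloride 19 (not isolated)
Conditions: Cp2Zr(H)Cl (1.2 equiv), THF, 23 °C; then I2 (1.2 equiv), 0 °C
Reagents that add atoms: iodine, II
Why: Schwartz hydrozirconation adds Zr–H syn across the terminal alkyne with zirconium on the terminal carbon, and iodinolysis of the C–Zr bond proceeds with retention, which fixes the E geometry.

Step 9
Reactants: 17 methyl 2-[(3S,6R)-6-methoxy-6-(pent-4-yn-1-yl)-1,2-dioxan-3-yl]acetate; 20 (E)-1-iodoundec-1-ene
Product: 21 methyl 2-[(3S,6R)-6-[(6E)-hexadec-6-en-4-yn-1-yl]-6-methoxy-1,2-dioxan-3-yl]acetate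
Conditions: Pd(PPh3)4 (5 mol%), CuI (10 mol%), Et3N (3 equiv), degassed THF, 23 °C
Reagents that add atoms: none
Why: Sonogashira coupling of a terminal alkyne with an (E)-alkenyl iodide runs at room temperature with retention of alkene geometry. A saturated dialkyl peroxide lacks the allylic or strained activation needed for insertion of zerovalent palladium, so the 1,2-dioxane should pass through unchanged.

Step 10
Reactants: 21 methyl 2-[(3S,6R)-6-[(6E)-hexadec-6-en-4-yn-1-yl]-6-methoxy-1,2-dioxan-3-yl]acetate
Product: 23 2-[(3S,6R)-6-[(6E)-hexadec-6-en-4-yn-1-yl]-6-methoxy-1,2-dioxan-3-yl]acetic acid, via lithium carboxylate 22 (not isolated)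
Conditions: LiOH·H2O (3 equiv), THF/H2O (3:1), 0 → 23 °C; then 0.5 M aq. HCl to pH 3–4, 0 °C
Reagents that add atoms: lithium hydroxide, [Li+].[OH-]
Why: Saponification of an unhindered methyl ester; the peroxyketal is stable to hydroxide, and once carboxylate 22 has formed the α-protons are no longer acidic enough for retro-oxa-Michael opening. Cold acidification to pH 3–4 frees the acid without hydrolysing the ketal.

## Compound list

1 | (5-chloropent-1-yn-1-yl)trimethylsilane | C[Si](C)(C)C#CCCCCl | starting material
2 | prop-2-yn-1-ol | C#CCO | starting material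
3 | [5-(trimethylsilyl)pent-4-yn-1-yl]magnesium chloride | C[Si](C)(C)C#CCCC[Mg]Cl | intermediate
4 | 4-[5-(trimethylsilyl)pent-4-yn-1-yl]-2,5-dihydro-1,2-oxamagnesole (chelated alkenylmagnesium alkoxide, drawn as monomer) | C[Si](C)(C)C#CCCCC1=C[Mg]OC1 | intermediate
5 | 2-methylidene-7-(trimethylsilyl)hept-6-yn-1-ol | C=C(CO)CCCC#C[Si](C)(C)C | intermediate
6 | triethyl orthoacetate | CCOC(C)(OCC)OCC | starting material
7 | {6-{[(1-ethoxyethenyl)oxy]methyl}hept-6-en-1-yn-1-yl}trimethylsilane (ketene acetal) | C=C(OCC)OCC(=C)CCCC#C[Si](C)(C)C | intermediate
8 | ethyl 4-methylidene-9-(trimethylsilyl)non-8-ynoate | CCOC(=O)CCC(=C)CCCC#C[Si](C)(C)C | intermediate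
9 | 4-methylidene-9-(trimethylsilyl)non-8-ynal | O=CCCC(=C)CCCC#C[Si](C)(C)C | intermediate
10 | (4R)-4-[3-methylidene-8-(trimethylsilyl)oct-7-yn-1-yl]oxetan-2-one | C=C(CCCC#C[Si](C)(C)C)CC[C@@H]1CC(=O)O1 | intermediate
11 | ketone O-oxide of (4R)-4-[3-oxo-8-(trimethylsilyl)oct-7-yn-1-yl]oxetan-2-one | C[Si](C)(C)C#CCCCC(=[O+][O-])CC[C@@H]1CC(=O)O1 | intermediate
12 | (4R)-4-[3-hydroperoxy-3-methoxy-8-(trimethylsilyl)oct-7-yn-1-yl]oxetan-2-one (both epimers at the ketal carbon) | C[Si](C)(C)C#CCCCC(OC)(OO)CC[C@@H]1CC(=O)O1 | intermediate
13 | potassium salt of hydroperoxide 12 | C[Si](C)(C)C#CCCCC(OC)(O[O-])CC[C@@H]1CC(=O)O1.[K+] | intermediate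
14 | potassium 2-[(3S)-6-methoxy-6-[5-(trimethylsilyl)pent-4-yn-1-yl]-1,2-dioxan-3-yl]acetate (C6 epimers) | C[Si](C)(C)C#CCCCC1(OC)CC[C@@H](CC(=O)[O-])OO1.[K+] | intermediate
15 | 2-[(3S)-6-methoxy-6-[5-(trimethylsilyl)pent-4-yn-1-yl]-1,2-dioxan-3-yl]acetic acid (C6 epimers) | C[Si](C)(C)C#CCCCC1(OC)CC[C@@H](CC(=O)O)OO1 | intermediate
16 | methyl 2-[(3S,6R)-6-methoxy-6-[5-(trimethylsilyl)pent-4-yn-1-yl]-1,2-dioxan-3-yl]acetate | C[Si](C)(C)C#CCCC[C@]1(OC)CC[C@@H](CC(=O)OC)OO1 | intermediate
17 | methyl 2-[(3S,6R)-6-methoxy-6-(pent-4-yn-1-yl)-1,2-dioxan-3-yl]acetate | C#CCCC[C@]1(OC)CC[C@@H](CC(=O)OC)OO1 | intermediate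
18 | undec-1-yne | CCCCCCCCCC#C | starting material
19 | chloridobis(cyclopentadienyl)[(1E)-undec-1-en-1-yl]zirconium | CCCCCCCCC/C=C/[Zr](Cl)(C1C=CC=C1)C1C=CC=C1 | intermediate
20 | (E)-1-iodoundec-1-ene | CCCCCCCCC/C=C/I | intermediate
21 | methyl 2-[(3S,6R)-6-[(6E)-hexadec-6-en-4-yn-1-yl]-6-methoxy-1,2-dioxan-3-yl]acetate | CCCCCCCCC/C=C/C#CCCC[C@]1(OC)CC[C@@H](CC(=O)OC)OO1 | intermediate
22 | lithium 2-[(3S,6R)-6-[(6E)-hexadec-6-en-4-yn-1-yl]-6-methoxy-1,2-dioxan-3-yl]acetate | CCCCCCCCC/C=C/C#CCCC[C@]1(OC)CC[C@@H](CC(=O)[O-])OO1.[Li+] | intermediate
23 | 2-[(3S,6R)-6-[(6E)-hexadec-6-en-4-yn-1-yl]-6-methoxy-1,2-dioxan-3-yl]acetic acid | CCCCCCCCC/C=C/C#CCCC[C@]1(OC)CC[C@@H](CC(=O)O)OO1 | target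

## Step count and risks

Total: 10 steps. Longest linear sequence: 9 steps (steps 1–7, 9 and 10, from chloride 1); step 8 is a one-step side branch.

**Step 6 (key step, proposed new method).** The most likely failure is attack of the peroxide anion at the lactone carbonyl of a second molecule (perester formation and oligomerisation) outrunning the displacement at the secondary carbon. A second possibility is slow closure of the C6 epimer that must place the long chain axially.

The fallback uses the known displacement of a sulfonate by a hydroperoxy ketal. It sets out from lactone 10 and returns at 17.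
- LiBH4 in THF reduces the lactone to (3R)-6-methylidene-11-(trimethylsilyl)undec-10-yne-1,3-diol F1.
- TBDPSCl and imidazole silylate the primary hydroxyl to give (3R)-1-[(tert-butyldiphenylsilyl)oxy]-6-methylidene-11-(trimethylsilyl)undec-10-yn-3-ol F2.
- MsCl and Et3N give the (3R)-methanesulfonate F3.
- Ozonolysis in CH2Cl2/MeOH, as in step 5, gives the hydroperoxy ketal methanesulfonate F4.
- KOtBu and 18-crown-6 in toluene close the ring by 6-exo-tet displacement with inversion, giving tert-butyl{2-[(3S)-6-methoxy-6-[5-(trimethylsilyl)pent-4-yn-1-yl]-1,2-dioxan-3-yl]ethoxy}diphenylsilane F5.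
- Bu4NF removes both silyl groups to give 2-[(3S)-6-methoxy-6-(pent-4-yn-1-yl)-1,2-dioxan-3-yl]ethan-1-ol F6.
- TEMPO and PhI(OAc)2 in MeCN/H2O oxidise the alcohol to 2-[(3S)-6-methoxy-6-(pent-4-yn-1-yl)-1,2-dioxan-3-yl]acetic acid F7.
- TsOH in MeOH, as in the first half of step 7, esterifies and equilibrates F7 to 17.

**Step 4.** Facial selectivity may be insufficient with this aldehyde, or the nucleophilic 1,1-disubstituted alkene may be acylated by the acetyl bromide/Lewis acid pair.

The fallback sets out from aldehyde 9 and returns at 10.
- Corey–Chaykovsky methylenation (Me3S+ I−, n-BuLi, THF) gives racemic 2-[3-methylidene-8-(trimethylsilyl)oct-7-yn-1-yl]oxirane F8.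
- Hydrolytic kinetic resolution uses the enantiomer of (salen)Co(OAc) that consumes the (S)-epoxide (salen = N,N′-bis(3,5-di-tert-butylsalicylidene)-1,2-cyclohexanediamine dianion). It leaves (2R)-2-[3-methylidene-8-(trimethylsilyl)oct-7-yn-1-yl]oxirane F9, at the cost of half the material.
- Ring-expanding carbonylation with [(salph)Al(THF)2][Co(CO)4] under CO inserts at the unsubstituted carbon with retention at the stereocentre and gives 10.

**Step 5.** Material may be lost by recombination of the ketone O-oxide with the expelled formaldehyde instead of capture by methanol, or by ozone attack on the silyl alkyne during over-exposure.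

The fallback avoids ozone. It sets out from 10 and returns at 12.
- Lemieux–Johnson cleavage (OsO4 cat., NaIO4, 2,6-lutidine, dioxane/H2O) gives (4R)-4-[3-oxo-8-(trimethylsilyl)oct-7-yn-1-yl]oxetan-2-one F10.
- HC(OMe)3 and pyridinium tosylate in MeOH give (4R)-4-[3,3-dimethoxy-8-(trimethylsilyl)oct-7-yn-1-yl]oxetan-2-one F11.
- Urea–hydrogen peroxide with Sc(OTf)3 (cat.) in MeOH exchanges one methoxy group for a hydroperoxy group and gives 12.

**Step 7.** The equilibrium at C6 may be only weakly biased, or prolonged exposure to protic acid may trigger heterolysis of the O–O bond before esterification is complete.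

The fallback replaces thermodynamic control by kinetic capture. It sets out from 15 and returns at 16.
- Me3SiCHN2 in toluene/MeOH gives methyl 2-[(3S)-6-methoxy-6-[5-(trimethylsilyl)pent-4-yn-1-yl]-1,2-dioxan-3-yl]acetate as the C6 epimer mixture F12.
- Catalytic Me3SiOTf with MeOSiMe3 in CH2Cl2 at −78 °C ionises the ketal to the peroxycarbenium ion, which should be captured axially to give 16.
- K2CO3 in MeOH, as in the second half of step 7, then gives 17.

**Step 9.** Triphenylphosphine released from the catalyst may slowly deoxygenate the peroxide, and copper-mediated homocoupling of the alkyne may consume 17.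

The fallback is free of palladium and phosphine and reverses the polarity. It sets out from 17 and returns at 21.
- N-iodosuccinimide and AgNO3 (cat.) in acetone give methyl 2-[(3S,6R)-6-(5-iodopent-4-yn-1-yl)-6-methoxy-1,2-dioxan-3-yl]acetate F13.
- F13 is coupled with alkenylzirconocene 19 (generated as in step 8) under CuCl mediation in THF to give 21.

## Further compounds

F1 | step 6 | (3R)-6-methylidene-11-(trimethylsilyl)undec-10-yne-1,3-diol | C=C(CCCC#C[Si](C)(C)C)CC[C@@H](O)CCO
F2 | step 6 | (3R)-1-[(tert-butyldiphenylsilyl)oxy]-6-methylidene-11-(trimethylsilyl)undec-10-yn-3-ol | C=C(CCCC#C[Si](C)(C)C)CC[C@@H](O)CCO[Si](c1ccccc1)(c1ccccc1)C(C)(C)C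
F3 | step 6 | (3R)-1-[(tert-butyldiphenylsilyl)oxy]-6-methylidene-11-(trimethylsilyl)undec-10-yn-3-yl methanesulfonate | C=C(CCCC#C[Si](C)(C)C)CC[C@@H](OS(C)(=O)=O)CCO[Si](c1ccccc1)(c1ccccc1)C(C)(C)C
F4 | step 6 | (3R)-1-[(tert-butyldiphenylsilyl)oxy]-6-hydroperoxy-6-methoxy-11-(trimethylsilyl)undec-10-yn-3-yl methanesulfonate (C6 epimers) | C[Si](C)(C)C#CCCCC(OC)(OO)CC[C@@H](OS(C)(=O)=O)CCO[Si](c1ccccc1)(c1ccccc1)C(C)(C)C
F5 | step 6 | tert-butyl{2-[(3S)-6-methoxy-6-[5-(trimethylsilyl)pent-4-yn-1-yl]-1,2-dioxan-3-yl]ethoxy}diphenylsilane (C6 epimers) | C[Si](C)(C)C#CCCCC1(OC)CC[C@@H](CCO[Si](c2ccccc2)(c2ccccc2)C(C)(C)C)OO1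
F6 | step 6 | 2-[(3S)-6-methoxy-6-(pent-4-yn-1-yl)-1,2-dioxan-3-yl]ethan-1-ol (C6 epimers) | C#CCCCC1(OC)CC[C@@H](CCO)OO1
F7 | step 6 | 2-[(3S)-6-methoxy-6-(pent-4-yn-1-yl)-1,2-dioxan-3-yl]acetic acid (C6 epimers) | C#CCCCC1(OC)CC[C@@H](CC(=O)O)OO1
F8 | step 4 | 2-[3-methylidene-8-(trimethylsilyl)oct-7-yn-1-yl]oxirane (racemic) | C=C(CCCC#C[Si](C)(C)C)CCC1CO1
F9 | step 4 | (2R)-2-[3-methylidene-8-(trimethylsilyl)oct-7-yn-1-yl]oxirane | C=C(CCCC#C[Si](C)(C)C)CC[C@@H]1CO1
F10 | step 5 | (4R)-4-[3-oxo-8-(trimethylsilyl)oct-7-yn-1-yl]oxetan-2-one | C[Si](C)(C)C#CCCCC(=O)CC[C@@H]1CC(=O)O1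
F11 | step 5 | (4R)-4-[3,3-dimethoxy-8-(trimethylsilyl)oct-7-yn-1-yl]oxetan-2-one | C[Si](C)(C)C#CCCCC(OC)(OC)CC[C@@H]1CC(=O)O1
F12 | step 7 | methyl 2-[(3S)-6-methoxy-6-[5-(trimethylsilyl)pent-4-yn-1-yl]-1,2-dioxan-3-yl]acetate (C6 epimer mixture) | C[Si](C)(C)C#CCCCC1(OC)CC[C@@H](CC(=O)OC)OO1
F13 | step 9 | methyl 2-[(3S,6R)-6-(5-iodopent-4-yn-1-yl)-6-methoxy-1,2-dioxan-3-yl]acetate | IC#CCCC[C@]1(OC)CC[C@@H](CC(=O)OC)OO1
A1 | alternative 1 | tert-butyl{2-[(3R)-6-methoxy-6-[5-(triisopropylsilyl)pent-4-yn-1-yl]-3,6-dihydro-1,2-dioxin-3-yl]ethoxy}diphenylsilane (C6 epimers; same spatial arrangement at C3 as the target) | CC(C)[Si](C(C)C)(C(C)C)C#CCCCC1(OC)C=C[C@@H](CCO[Si](c2ccccc2)(c2ccccc2)C(C)(C)C)OO1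
A2 | alternative 1 | acyclic bis-allylic mixed peroxyketal (ring-closing metathesis substrate) | C=C[C@@H](CCO[Si](c1ccccc1)(c1ccccc1)C(C)(C)C)OOC(OC)(C=C)CCCC#C[Si](C(C)C)(C(C)C)C(C)C
A3 | alternative 2 | methyl 2-[(3S,6R)-6-[(6E)-hexadec-6-en-4-yn-1-yl]-6-methoxy-1,2-dioxan-3-yl]acetate (same structure as 21) | CCCCCCCCC/C=C/C#CCCC[C@]1(OC)CC[C@@H](CC(=O)OC)OO1
A4 | alternative 2 | 1-[(6E)-hexadec-6-en-4-yn-1-yl]-1-methoxycyclopropane | CCCCCCCCC/C=C/C#CCCCC1(OC)CC1
A5 | alternative 2 | methyl 3-methoxy-3-[(triethylsilyl)peroxy]propanoate | COC(=O)CC(OC)OO[Si](CC)(CC)CC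
A6 | alternative 3 | tert-butyl{2-[(3S,6R)-6-[(6E)-hexadec-6-en-4-yn-1-yl]-6-methoxy-1,2-dioxan-3-yl]ethoxy}diphenylsilane | CCCCCCCCC/C=C/C#CCCC[C@]1(OC)CC[C@@H](CCO[Si](c2ccccc2)(c2ccccc2)C(C)(C)C)OO1
A7 | alternative 3 | α-methoxy acid carrying the C3 hydroperoxide (anodic decarboxylation substrate) | CCCCCCCCC/C=C/C#CCCCC(OC)(C(=O)O)CC[C@@H](CCO[Si](c1ccccc1)(c1ccccc1)C(C)(C)C)OO
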